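**Retrosynthetic overview**

1. Feature: ring A is a benzene ring whose carbons carry, in order, the depside ester carbonyl (C1), OH (C2), H (C3), OH (C4), H (C5) and pentyl (C6). This 1-acyl-2,4-dioxy-6-alkyl array is what a dienylketene gives on 6π closure. Ring B (the 6-propylsalicylate unit, esterified at its C4 oxygen) is taken intact from 5-propylresorcinol.
2. Key disconnection: ring A is opened at C1–C2, C2–C3 and C4–C5 (and at C5–C6, the bond made by the Wolff shift). This gives the ring B aryl ester of (2E)-3-(diazoacetyl)oct-2-enoic acid and (triisopropylsilyloxy)ethyne, the latter made from ethynyl(trimethyl)silane by acetylide oxygenation, O-silylation and C-desilylation.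
3. The diazoketone is traced to a methyl ketone by detrifluoroacetylative diazo transfer, because acylating diazomethane would compete with dipolar cycloaddition to the doubly activated alkene. The methyl ketone is the ester of the ring B phenol with (2E)-3-acetyloct-2-enoic acid, the acid-catalysed aldol condensation product of octan-2-one and glyoxylic acid.
4. The ring B phenol comes from 5-propylresorcinol by carboxylation, benzyl ester formation, temporary allylation of the 4-hydroxyl, benzylation of the chelated 2-hydroxyl and deallylation.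
5. Ring order: ring B is present from the start; ring A is the only ring formed (key step), after which fluoride and hydrogenolysis free the phenols and the acid.

Key step: step 11

Remark: the target has no stereocentre; the one stereochemical element in the route is the E alkene of the C8 acid fragment, set in step 6 and consumed in step 11.

**Route**

Step 1
Reactants: 1 5-propylresorcinol
Product: 2 2,4-dihydroxy-6-propylbenzoic acid
Conditions: MeOMgOCO2Me (2 M in DMF, 3 equiv), 120 °C; then aq. HCl, 0 °C
Reagents that add atoms: methyl magnesium carbonate COC(=O)O[Mg]OC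
Why: Stiles carboxylation, a chelation-directed Kolbe–Schmitt-type reaction, should place CO2 on the ring carbon ortho to one hydroxyl and para to the other (between OH and propyl), as it does for the 5-pentyl homologue.

Step 2
Reactants: 2 2,4-dihydroxy-6-propylbenzoic acid
Product: 3 benzyl 2,4-dihydroxy-6-propylbenzoate
Conditions: BnBr (1.05 equiv), KHCO3 (1.2 equiv), DMF, rt
Reagents that add atoms: benzyl bromide BrCc1ccccc1
Why: Hydrogencarbonate ionises only the carboxylic acid, so SN2 O-alkylation by benzyl bromide should give the ester and leave both phenols untouched.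

Step 3
Reactants: 3 benzyl 2,4-dihydroxy-6-propylbenzoate
Product: 4 benzyl 2-hydroxy-4-(prop-2-en-1-yloxy)-6-propylbenzoate
Conditions: allyl bromide (1.1 equiv), K2CO3 (1.2 equiv), acetone, reflux
Reagents that add atoms: allyl bromide C=CCBr
Why: Williamson etherification is selective for the 4-hydroxyl because the 2-hydroxyl is hydrogen-bonded to the ester carbonyl and is the weaker acid and nucleophile under mild carbonate conditions.

Step 4
Reactants: 4 benzyl 2-hydroxy-4-(prop-2-en-1-yloxy)-6-propylbenzoate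
Product: 5 benzyl 2-(benzyloxy)-4-(prop-2-en-1-yloxy)-6-propylbenzoate
Conditions: BnBr (1.5 equiv), K2CO3 (2 equiv), Bu4NI (cat.), DMF, 60 °C
Reagents that add atoms: benzyl bromide BrCc1ccccc1
Why: With the 4-position blocked, more forcing Williamson conditions (polar aprotic solvent, iodide catalysis, heat) should alkylate the chelated 2-hydroxyl, and the allyl ether is inert.

Step 5
Reactants: 5 benzyl 2-(benzyloxy)-4-(prop-2-en-1-yloxy)-6-propylbenzoate
Product: 6 benzyl 2-(benzyloxy)-4-hydroxy-6-propylbenzoate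
Conditions: Pd(PPh3)4 (3 mol %), morpholine (3 equiv), THF, rt
Reagents that add atoms: none
Why: Tsuji–Trost deallylation: zerovalent palladium ionises the allyl aryl ether to a π-allyl complex and the phenoxide, morpholine takes up the allyl group, and the benzyl ether and benzyl ester do not react.

Step 6
Reactants: 7 octan-2-one; 8 glyoxylic acid (charged as its monohydrate)
Product: 9 (2E)-3-acetyloct-2-enoic acid
Conditions: 85% H3PO4, 7 (3 equiv), 80 °C; NaHCO3 extraction, acidification, crystallisation
Reagents that add atoms: none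
Why: Acid-catalysed aldol condensation through the more substituted enol of the methyl ketone (C3 of 7) and dehydration should give the open-chain E acid as the thermodynamic isomer, since any Z isomer closes to a neutral hydroxybutenolide that stays behind on hydrogencarbonate extraction.

Step 7
Reactants: 6 benzyl 2-(benzyloxy)-4-hydroxy-6-propylbenzoate; 9 (2E)-3-acetyloct-2-enoic acid
Product: 10 benzyl 4-{[(2E)-3-acetyloct-2-enoyl]oxy}-2-(benzyloxy)-6-propylbenzoate
Conditions: EDC·HCl (1.3 equiv), DMAP (0.1 equiv), CH2Cl2, 0 °C to rt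
Reagents that add atoms: none
Why: Steglich esterification: the carbodiimide and DMAP turn the acid into an acylpyridinium ion that the only free phenol of 6 intercepts, and the E acid cannot divert to a cyclic pseudo-ester.

Step 8
Reactants: 10 benzyl 4-{[(2E)-3-acetyloct-2-enoyl]oxy}-2-(benzyloxy)-6-propylbenzoate
Product: 12 benzyl 2-(benzyloxy)-4-{[(2E)-3-(diazoacetyl)oct-2-enoyl]oxy}-6-propylbenzoate, via trifluoroacetyl ketone 11 (not isolated)
Conditions: LiN(SiMe3)2 (1.1 equiv), THF, −78 °C; CF3CO2CH2CF3 (1.2 equiv), −78 °C; cold dilute HCl work-up; then MeSO2N3 (1.5 equiv), Et3N (1.5 equiv), H2O (1 equiv), MeCN, rt; neutral work-up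
Reagents that add atoms: methanesulfonyl azide CS(=O)(=O)N=[N+]=[N-] (the two diazo nitrogens of 12); 2,2,2-trifluoroethyl trifluoroacetate O=C(OCC(F)(F)F)C(F)(F)F (trifluoroacetyl group of 11 only)
Why: Danheiser detrifluoroacetylative diazo transfer: kinetic deprotonation of the methyl ketone and C-trifluoroacetylation activate that one carbon, to which the sulfonyl azide transfers N2 with loss of the trifluoroacetyl group, and this avoids diazomethane, which would add as a 1,3-dipole to the ene-dicarbonyl alkene.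

Step 9
Reactants: 13 ethynyl(trimethyl)silane
Product: 16 triisopropyl{[(trimethylsilyl)ethynyl]oxy}silane, via lithium acetylide 14 (not isolated), via lithium ynolate 15 (not isolated)
Conditions: LiN(SiMe3)2 (2.2 equiv), THF, −78 °C; t-BuOOH (1.0 equiv, in decane), −78 to 0 °C; i-Pr3SiOSO2CF3 (1.1 equiv), −78 to 0 °C
Reagents that add atoms: tert-butyl hydroperoxide CC(C)(C)OO; triisopropylsilyl trifluoromethanesulfonate CC(C)[Si](OS(=O)(=O)C(F)(F)F)(C(C)C)C(C)C
Why: Julia oxygenation of a lithium acetylide by lithium tert-butyl peroxide should give the ynolate, and the bulky silyl triflate should silylate it on oxygen (Kowalski-type ynol silyl ether formation).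

Step 10
Reactants: 16 triisopropyl{[(trimethylsilyl)ethynyl]oxy}silane
Product: 17 (ethynyloxy)triisopropylsilane, i.e. (triisopropylsilyloxy)ethyne
Conditions: K2CO3 (0.1 equiv), MeOH, 0 °C; pentane extraction, concentration in the cold; used at once
Reagents that add atoms: none
Why: Base-catalysed methanolysis of an alkynylsilane: methoxide attacks the unhindered trimethylsilyl group on carbon and releases an acetylide far faster than it attacks the triisopropylsilyl group on oxygen.

Step 11
Reactants: 12 benzyl 2-(benzyloxy)-4-{[(2E)-3-(diazoacetyl)oct-2-enoyl]oxy}-6-propylbenzoate; 17 (triisopropylsilyloxy)ethyne (2 equiv)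
Product: 21 benzyl 2-(benzyloxy)-4-{[2-hydroxy-6-pentyl-4-(triisopropylsilyloxy)benzoyl]oxy}-6-propylbenzoate, via vinylketene 18 (not isolated), via cyclobutenone 19 (not isolated), via dienylketene 20 (not isolated)
Conditions: ClCH2CH2Cl (0.05 M), argon, hν (365 nm LEDs), 20 °C; then 80 °C
Reagents that add atoms: none
Why: Light expels N2 from 12 and the alkenyl carbon (later C6) shifts from the carbonyl carbon to the diazo carbon (later C5) in a photochemical Wolff rearrangement, giving vinylketene 18 whose ketene carbonyl carbon is the later C2. The polarised siloxyalkyne adds across the ketene C=C in a [2+2] cycloaddition (C2–C3 and C4–C5) to the 4-alkenylcyclobutenone 19, which on warming opens by 4π electrocyclic cleavage of its C2–C5 bond to dienylketene 20; 6π electrocyclic closure then joins C1 to C2 and the cyclohexadienone enolises to the phenol. This is the second-generation Danheiser benzannulation of an unsaturated α-diazoketone with a siloxyalkyne, applied here to a 3-acylacrylate ester. Ring A, the only ring formed, is closed as a six-membered carbocycle in the thermal 6π electrocyclisation, and no stereocentre is created because the sp3 carbons of 19 and of the dienone become aromatic. The regiochemistry needed (silyloxy at C4, meta to the new C2 hydroxyl) follows from bonding of the unsubstituted, nucleophilic alkyne carbon to the electrophilic ketene carbonyl carbon, and the E alkene keeps the ester carbonyl away from the ketene (no 2-pyranone) and leaves only hydrogen on the inner side of the closing triene terminus. Light of 365 nm should excite the diazoketone but not the aryl ester (no photo-Fries shift), and the excess of 17 should outrun capture of the ketenes by the chelated product phenol.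

Step 12
Reactants: 21 benzyl 2-(benzyloxy)-4-{[2-hydroxy-6-pentyl-4-(triisopropylsilyloxy)benzoyl]oxy}-6-propylbenzoate
Product: 22 benzyl 2-(benzyloxy)-4-[(2,4-dihydroxy-6-pentylbenzoyl)oxy]-6-propylbenzoate
Conditions: Bu4NF (1.2 equiv), AcOH (1.5 equiv), THF, 0 °C
Reagents that add atoms: none
Why: Fluoride cleaves the aryl silyl ether (Si–F bond formation), and the acetic acid buffer keeps the liberated phenoxide from transacylating the depside ester.

Step 13
Reactants: 22 benzyl 2-(benzyloxy)-4-[(2,4-dihydroxy-6-pentylbenzoyl)oxy]-6-propylbenzoate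
Product: 23 4-[(2,4-dihydroxy-6-pentylbenzoyl)oxy]-2-hydroxy-6-propylbenzoic acid (CNP0324314.0)
Conditions: H2 (1 atm), 10% Pd/C, EtOAc, rt
Reagents that add atoms: none
Why: Heterogeneous catalytic hydrogenolysis should cleave both benzylic C–O bonds (ether and ester) under neutral conditions that leave the aryl ester, the arenes and the salicylic acid untouched.

**Compound list**

1 | 5-propylbenzene-1,3-diol (5-propylresorcinol) | CCCc1cc(O)cc(O)c1 | starting material
2 | 2,4-dihydroxy-6-propylbenzoic acid | CCCc1cc(O)cc(O)c1C(=O)O | intermediate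
3 | benzyl 2,4-dihydroxy-6-propylbenzoate | CCCc1cc(O)cc(O)c1C(=O)OCc1ccccc1 | intermediate
4 | benzyl 2-hydroxy-4-(prop-2-en-1-yloxy)-6-propylbenzoate | CCCc1cc(OCC=C)cc(O)c1C(=O)OCc1ccccc1 | intermediate
5 | benzyl 2-(benzyloxy)-4-(prop-2-en-1-yloxy)-6-propylbenzoate | CCCc1cc(OCC=C)cc(OCc2ccccc2)c1C(=O)OCc1ccccc1 | intermediate
6 | benzyl 2-(benzyloxy)-4-hydroxy-6-propylbenzoate | CCCc1cc(O)cc(OCc2ccccc2)c1C(=O)OCc1ccccc1 | intermediate
7 | octan-2-one | CCCCCCC(C)=O | starting material
8 | glyoxylic acid (used as the monohydrate) | O=CC(=O)O | starting material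
9 | (2E)-3-acetyloct-2-enoic acid | CCCCC/C(C(C)=O)=C\C(=O)O | intermediate
10 | benzyl 4-{[(2E)-3-acetyloct-2-enoyl]oxy}-2-(benzyloxy)-6-propylbenzoate | CCCCC/C(C(C)=O)=C\C(=O)Oc1cc(OCc2ccccc2)c(C(=O)OCc2ccccc2)c(CCC)c1 | intermediate
11 | benzyl 2-(benzyloxy)-6-propyl-4-{[(2E)-3-(4,4,4-trifluoro-3-oxobutanoyl)oct-2-enoyl]oxy}benzoate (trifluoroacetyl ketone) | CCCCC/C(C(=O)CC(=O)C(F)(F)F)=C\C(=O)Oc1cc(OCc2ccccc2)c(C(=O)OCc2ccccc2)c(CCC)c1 | intermediate
12 | benzyl 2-(benzyloxy)-4-{[(2E)-3-(diazoacetyl)oct-2-enoyl]oxy}-6-propylbenzoate | CCCCC/C(C(=O)C=[N+]=[N-])=C\C(=O)Oc1cc(OCc2ccccc2)c(C(=O)OCc2ccccc2)c(CCC)c1 | intermediate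
13 | ethynyl(trimethyl)silane | C#C[Si](C)(C)C | starting material
14 | lithium (trimethylsilyl)acetylide | [Li]C#C[Si](C)(C)C | intermediate
15 | lithium 2-(trimethylsilyl)ethynolate | [Li]OC#C[Si](C)(C)C | intermediate
16 | triisopropyl{[(trimethylsilyl)ethynyl]oxy}silane | CC(C)[Si](OC#C[Si](C)(C)C)(C(C)C)C(C)C | intermediate
17 | (ethynyloxy)triisopropylsilane | C#CO[Si](C(C)C)(C(C)C)C(C)C | intermediate
18 | benzyl 2-(benzyloxy)-4-{[(2E)-3-(2-oxoethenyl)oct-2-enoyl]oxy}-6-propylbenzoate (vinylketene) | CCCCC/C(C=C=O)=C\C(=O)Oc1cc(OCc2ccccc2)c(C(=O)OCc2ccccc2)c(CCC)c1 | intermediate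
19 | benzyl 2-(benzyloxy)-4-{[(2E)-3-[4-oxo-2-(triisopropylsilyloxy)cyclobut-2-en-1-yl]oct-2-enoyl]oxy}-6-propylbenzoate (cyclobutenone, racemic) | CCCCC/C(C1C(=O)C=C1O[Si](C(C)C)(C(C)C)C(C)C)=C\C(=O)Oc1cc(OCc2ccccc2)c(C(=O)OCc2ccccc2)c(CCC)c1 | intermediate
20 | benzyl 2-(benzyloxy)-4-{[(2E)-3-[(1E)-4-oxo-2-(triisopropylsilyloxy)buta-1,3-dien-1-yl]oct-2-enoyl]oxy}-6-propylbenzoate (dienylketene) | CCCCC/C(/C=C(\C=C=O)O[Si](C(C)C)(C(C)C)C(C)C)=C\C(=O)Oc1cc(OCc2ccccc2)c(C(=O)OCc2ccccc2)c(CCC)c1 | intermediate
21 | benzyl 2-(benzyloxy)-4-{[2-hydroxy-6-pentyl-4-(triisopropylsilyloxy)benzoyl]oxy}-6-propylbenzoate | CCCCCc1cc(O[Si](C(C)C)(C(C)C)C(C)C)cc(O)c1C(=O)Oc1cc(OCc2ccccc2)c(C(=O)OCc2ccccc2)c(CCC)c1 | intermediate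
22 | benzyl 2-(benzyloxy)-4-[(2,4-dihydroxy-6-pentylbenzoyl)oxy]-6-propylbenzoate | CCCCCc1cc(O)cc(O)c1C(=O)Oc1cc(OCc2ccccc2)c(C(=O)OCc2ccccc2)c(CCC)c1 | intermediate
23 | 4-[(2,4-dihydroxy-6-pentylbenzoyl)oxy]-2-hydroxy-6-propylbenzoic acid (CNP0324314.0) | CCCCCc1cc(O)cc(O)c1C(=O)Oc1cc(O)c(C(=O)O)c(CCC)c1 | target

**Step count**

Total step count: 13.
Longest linear sequence: 10 steps (steps 1–5, 7, 8, 11, 12, 13).

**Steps most likely to fail**

Step 11 (key step). The ketenes may be consumed by the chelated phenol of the product or by dimerisation, the alkene may photoisomerise so that the ester carbonyl captures the ketene, or the cyclobutenone may not open and reclose cleanly. The fallback brings ring A in preformed and makes the depside bond by classical esterification. It sets out from 6 and comes back to the route at 23. Commercial olivetolic acid (2,4-dihydroxy-6-pentylbenzoic acid) would be perbenzylated (BnBr, K2CO3, DMF, 60 °C) to benzyl 2,4-bis(benzyloxy)-6-pentylbenzoate F1. Saponification (KOH, aqueous DMSO, 80 °C) would give 2,4-bis(benzyloxy)-6-pentylbenzoic acid F2. Its mixed anhydride with (CF3CO)2O in toluene at rt would acylate the phenol of 6 to benzyl 2-(benzyloxy)-4-{[2,4-bis(benzyloxy)-6-pentylbenzoyl]oxy}-6-propylbenzoate F3. Hydrogenolysis (H2, 10% Pd/C, EtOAc) of all four benzyl groups would then give 23.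

Step 8. The lithium enolate may attack the aryl ester or add to the ene-dicarbonyl alkene of a second molecule, or the aryl ester may be cleaved during the amine and water stage. The fallback makes the diazoketone before the depside ester exists. It sets out from 9 and comes back at 12. Acid 9 would be esterified with 2-(trimethylsilyl)ethanol (EDC·HCl, DMAP, CH2Cl2) to 2-(trimethylsilyl)ethyl (2E)-3-acetyloct-2-enoate F4. Treatment with LiN(SiMe3)2 and CF3CO2CH2CF3 at −78 °C would give the trifluoroacetyl ketone 2-(trimethylsilyl)ethyl (2E)-3-(4,4,4-trifluoro-3-oxobutanoyl)oct-2-enoate F5. Diazo transfer (MeSO2N3, Et3N, H2O, MeCN) would give 2-(trimethylsilyl)ethyl (2E)-3-(diazoacetyl)oct-2-enoate F6. Bu4NF in THF at 0 °C, followed by acidification with cold phosphate buffer, would release (2E)-3-(diazoacetyl)oct-2-enoic acid F7. This acid would be coupled with 6 (EDC·HCl, DMAP, CH2Cl2, 0 °C) to give 12.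

Step 10. Methoxide may also strip the oxygen-bound silyl group, methanol may add to the ynol ether, or the volatile terminal alkyne may be lost on concentration. The fallback skips the C-desilylation and carries the trimethylsilyl group through the benzannulation. It sets out from 16 (with 12) and comes back at 21. Irradiation of 12 with 16 under the conditions of step 11 would pass through vinylketene 18, the C-silylated cyclobutenone benzyl 2-(benzyloxy)-4-{[(2E)-3-[4-oxo-2-(triisopropylsilyloxy)-3-(trimethylsilyl)cyclobut-2-en-1-yl]oct-2-enoyl]oxy}-6-propylbenzoate F8 and the C-silylated dienylketene benzyl 2-(benzyloxy)-4-{[(2E)-3-[(1E)-4-oxo-2-(triisopropylsilyloxy)-3-(trimethylsilyl)buta-1,3-dien-1-yl]oct-2-enoyl]oxy}-6-propylbenzoate F9. The product would be benzyl 2-(benzyloxy)-4-{[2-hydroxy-6-pentyl-4-(triisopropylsilyloxy)-3-(trimethylsilyl)benzoyl]oxy}-6-propylbenzoate F10, with the silyl-bearing alkyne carbon bonded to the ketene carbonyl carbon. Ipso-protodesilylation of the electron-rich C3 position (CF3CO2H, CH2Cl2, 0 °C) would then give 21.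

**Further compounds**

F1 | step 11 | benzyl 2,4-bis(benzyloxy)-6-pentylbenzoate | CCCCCc1cc(OCc2ccccc2)cc(OCc2ccccc2)c1C(=O)OCc1ccccc1
F2 | step 11 | 2,4-bis(benzyloxy)-6-pentylbenzoic acid | CCCCCc1cc(OCc2ccccc2)cc(OCc2ccccc2)c1C(=O)O
F3 | step 11 | benzyl 2-(benzyloxy)-4-{[2,4-bis(benzyloxy)-6-pentylbenzoyl]oxy}-6-propylbenzoate | CCCCCc1cc(OCc2ccccc2)cc(OCc2ccccc2)c1C(=O)Oc1cc(OCc2ccccc2)c(C(=O)OCc2ccccc2)c(CCC)c1
F4 | step 8 | 2-(trimethylsilyl)ethyl (2E)-3-acetyloct-2-enoate | CCCCC/C(C(C)=O)=C\C(=O)OCC[Si](C)(C)C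
F5 | step 8 | 2-(trimethylsilyl)ethyl (2E)-3-(4,4,4-trifluoro-3-oxobutanoyl)oct-2-enoate | CCCCC/C(C(=O)CC(=O)C(F)(F)F)=C\C(=O)OCC[Si](C)(C)C
F6 | step 8 | 2-(trimethylsilyl)ethyl (2E)-3-(diazoacetyl)oct-2-enoate | CCCCC/C(C(=O)C=[N+]=[N-])=C\C(=O)OCC[Si](C)(C)C
F7 | step 8 | (2E)-3-(diazoacetyl)oct-2-enoic acid | CCCCC/C(C(=O)C=[N+]=[N-])=C\C(=O)O
F8 | step 10 | benzyl 2-(benzyloxy)-4-{[(2E)-3-[4-oxo-2-(triisopropylsilyloxy)-3-(trimethylsilyl)cyclobut-2-en-1-yl]oct-2-enoyl]oxy}-6-propylbenzoate | CCCCC/C(C1C(=O)C([Si](C)(C)C)=C1O[Si](C(C)C)(C(C)C)C(C)C)=C\C(=O)Oc1cc(OCc2ccccc2)c(C(=O)OCc2ccccc2)c(CCC)c1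
F9 | step 10 | benzyl 2-(benzyloxy)-4-{[(2E)-3-[(1E)-4-oxo-2-(triisopropylsilyloxy)-3-(trimethylsilyl)buta-1,3-dien-1-yl]oct-2-enoyl]oxy}-6-propylbenzoate | CCCCC/C(/C=C(\C([Si](C)(C)C)=C=O)O[Si](C(C)C)(C(C)C)C(C)C)=C\C(=O)Oc1cc(OCc2ccccc2)c(C(=O)OCc2ccccc2)c(CCC)c1
F10 | step 10 | benzyl 2-(benzyloxy)-4-{[2-hydroxy-6-pentyl-4-(triisopropylsilyloxy)-3-(trimethylsilyl)benzoyl]oxy}-6-propylbenzoate | CCCCCc1cc(O[Si](C(C)C)(C(C)C)C(C)C)c([Si](C)(C)C)c(O)c1C(=O)Oc1cc(OCc2ccccc2)c(C(=O)OCc2ccccc2)c(CCC)c1
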